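**Plan**
1. Retrosynthesis: after removal of two silyl groups, ring A is cut at C4a–C5 and C8–C8a. Further cuts are C3–C1' (ring C to ring B) and C6–C7 (ketene acetal carbon to acyl carbon) inside the four-carbon unit.
2. Enabling feature: ring A shares only its C4a–C8a edge with the 4-pyranone ring C. C5 (OMe), C6 (prenyl), C7 (OH) and C8 (hydroxyalkyl) form one contiguous chain with the oxygen pattern of a 1,1-dimethoxy-3-siloxy diene.
3. Forward, rings C and B: 4H-pyran-4-one is dibrominated and joined to ring B by a single Suzuki coupling. The remaining C–Br marks the enone that becomes C4a=C8a.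
4. Forward, ring A: prenylketene dimethyl acetal is acylated with a chiral 4-silyloxyhexenoyl chloride and enol-silylated to the diene. Ring A then forms last by annulation with loss of methanol and HBr.
5. Stereochemistry: the single (R) centre comes from a Corey–Bakshi–Shibata reduction of an isopropenyl ketone and is carried through unchanged.

Key step: step 12

Remark: at the carbinol carbon the priority order O > isopropenyl carbon > CH2 > H holds in every compound, so the descriptor stays R throughout. All compounds marked as starting materials are taken as commercial.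

Step 1
Reactants: 1 methyl 4-chloro-4-oxobutanoate
Product: 2 methyl 4-[methoxy(methyl)amino]-4-oxobutanoate
Conditions: MeNHOMe·HCl (1.1 equiv), Et3N (2.2 equiv), CH2Cl2, 0 → 23 °C
Reagents that add atoms: N,O-dimethylhydroxylamine hydrochloride, CNOC.Cl
Why: N-acylation of the hydroxylamine by the acid chloride is much faster than attack on the methyl ester and should give the Weinreb amide cleanly.

Step 2
Reactants: 2 methyl 4-[methoxy(methyl)amino]-4-oxobutanoate; 3 isopropenylmagnesium bromide
Product: 4 methyl 5-methyl-4-oxohex-5-enoate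
Conditions: 3 (1.2 equiv), THF, −78 → −15 °C; inverse quench into cold 1 M HCl
Reagents that add atoms: none
Why: Weinreb ketone synthesis, in which the amide is the more reactive acyl group at low temperature and the enone is released only on the acidic quench, so over-addition and conjugate addition should not intervene.

Step 3
Reactants: 4 methyl 5-methyl-4-oxohex-5-enoate
Product: 5 methyl (4R)-4-hydroxy-5-methylhex-5-enoate
Conditions: (S)-2-methyl-CBS-oxazaborolidine (0.15 equiv), catecholborane (1.6 equiv), toluene, −78 °C; MeOH, then pH 9 buffer wash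
Reagents that add atoms: none
Why: Corey–Bakshi–Shibata reduction, in which isopropenyl acts as the large and CH2CH2CO2Me as the small group, so the (S)-catalyst should deliver hydride to the Si face and set the (R)-carbinol, while catecholborane spares the ester and the 1,1-disubstituted alkene.

Step 4
Reactants: 5 methyl (4R)-4-hydroxy-5-methylhex-5-enoate
Product: 6 methyl (4R)-4-(tert-butyldimethylsilyloxy)-5-methylhex-5-enoate
Conditions: TBSOTf (1.2 equiv), 2,6-lutidine (1.5 equiv), CH2Cl2, −78 → 0 °C
Reagents that add atoms: tert-butyldimethylsilyl triflate, CC(C)(C)[Si](C)(C)OS(=O)(=O)C(F)(F)F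
Why: O-silylation with a silyl triflate is fast at low temperature and should outrun lactonization of the γ-hydroxy ester, and the C–O bond of the stereocentre is not touched.

Step 5
Reactants: 6 methyl (4R)-4-(tert-butyldimethylsilyloxy)-5-methylhex-5-enoate
Product: 7 (4R)-4-(tert-butyldimethylsilyloxy)-5-methylhex-5-enoic acid
Conditions: LiOH (2 equiv), THF/MeOH/H2O, 0 → 23 °C; 1 M HCl to pH 4
Reagents that add atoms: lithium hydroxide, [Li+].[OH-]
Why: Saponification of a methyl ester, in which the secondary silyl ether tolerates LiOH and the stereocentre, being γ to the carbonyl group, cannot epimerize.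

Step 6
Reactants: 8 5-bromo-2-methylpent-2-ene; 9 tetramethyl orthocarbonate
Product: 11 6,6,6-trimethoxy-2-methylhex-2-ene, via 4-methylpent-3-enylmagnesium bromide 10 (not isolated)
Conditions: Mg, Et2O, reflux; 9 (1.5 equiv), Et2O → toluene, 70 °C; cold NH4Cl/NH3 buffer (pH 8)
Reagents that add atoms: none
Why: Grignard substitution of one methoxy group of an orthocarbonate (the ortho ester counterpart of the Bodroux–Chichibabin aldehyde synthesis) should stop at the ortho ester, which ionizes less readily than the orthocarbonate.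

Step 7
Reactants: 11 6,6,6-trimethoxy-2-methylhex-2-ene
Product: 12 1,1-dimethoxy-5-methylhexa-1,4-diene (prenylketene dimethyl acetal)
Conditions: Al(OtBu)3 (1.0 equiv), neat, 170–190 °C, tBuOH distilled off; then distillation at reduced pressure
Reagents that add atoms: none
Why: Aluminium alkoxide-assisted thermal β-elimination of methanol from an ortho ester is the classical entry to alkylketene acetals, because aluminium binds the methoxide and the hindered tert-butanol leaves without exchanging into the acetal.

Step 8
Reactants: 7 (4R)-4-(tert-butyldimethylsilyloxy)-5-methylhex-5-enoic acid; 12 1,1-dimethoxy-5-methylhexa-1,4-diene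
Product: 14 (6R)-6-(tert-butyldimethylsilyloxy)-1,1-dimethoxy-7-methyl-2-(3-methylbut-2-enyl)octa-1,7-dien-3-one, via acid chloride 13 (not isolated)
Conditions: 1-chloro-N,N,2-trimethylprop-1-enylamine (1.1 equiv), CH2Cl2, 0 °C; 12 (1.5 equiv), 2,6-lutidine (1.3 equiv), 0 → 23 °C; Et3N-deactivated silica
Reagents that add atoms: none
Why: C-acylation of a ketene acetal by an acid chloride, in which the chloroenamine makes 13 under neutral conditions that spare the silyl ether and lutidine removes the very acidic α-proton of the acylated dimethoxycarbenium ion before chloride can demethylate it.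

Step 9
Reactants: 14 (6R)-6-(tert-butyldimethylsilyloxy)-1,1-dimethoxy-7-methyl-2-(3-methylbut-2-enyl)octa-1,7-dien-3-one
Product: 16 (3Z,6R)-6-(tert-butyldimethylsilyloxy)-1,1-dimethoxy-7-methyl-2-(3-methylbut-2-enyl)-3-(trimethylsilyloxy)octa-1,3,7-triene, via lithium enolate 15 (not isolated)
Conditions: LDA (1.1 equiv), THF, −78 °C; TMSCl (1.3 equiv), −78 → 0 °C; pentane, filtration, used crude
Reagents that add atoms: chlorotrimethylsilane, C[Si](C)(C)Cl
Why: Kinetic deprotonation at the only enolizable carbon and O-silylation, as used for the parent 1,1-dimethoxy-3-siloxybutadiene, and the bulky alkenyl group on the carbonyl carbon should favour the (Z)-enolate, which points the side chain outward in the s-cis diene.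

Step 10
Reactants: 17 4H-pyran-4-one
Product: 19 3,5-dibromo-4H-pyran-4-one, via 3-bromo-4H-pyran-4-one 18 (not isolated)
Conditions: Br2 (2.3 equiv), pyridine (2.5 equiv), CH2Cl2, 0 → 40 °C
Reagents that add atoms: bromine, BrBr
Why: α-Halogenation of an enone by bromine addition and dehydrobromination should take place at both equivalent nucleophilic positions C3 and C5 of the vinylogous ester.

Step 11
Reactants: 19 3,5-dibromo-4H-pyran-4-one; 20 4-(tert-butyldimethylsilyloxy)phenylboronic acid
Product: 21 3-bromo-5-[4-(tert-butyldimethylsilyloxy)phenyl]-4H-pyran-4-one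
Conditions: 19 (2 equiv), Pd(OAc)2 (3 mol %), SPhos (6 mol %), K3PO4 (2 equiv), toluene/H2O 20:1, 50 °C; excess 19 recovered
Reagents that add atoms: none
Why: Suzuki–Miyaura coupling at an sp2 C–Br bond α to the carbonyl group, as practised on 3-halochromones, should be held at monoarylation by the excess of symmetrical 19 and by the electron-rich aryl group that slows the second oxidative addition.

Step 12
Reactants: 21 3-bromo-5-[4-(tert-butyldimethylsilyloxy)phenyl]-4H-pyran-4-one; 16 (3Z,6R)-6-(tert-butyldimethylsilyloxy)-1,1-dimethoxy-7-methyl-2-(3-methylbut-2-enyl)-3-(trimethylsilyloxy)octa-1,3,7-triene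
Product: 26 8-[(2R)-2-(tert-butyldimethylsilyloxy)-3-methylbut-3-enyl]-3-[4-(tert-butyldimethylsilyloxy)phenyl]-7-hydroxy-5-methoxy-6-(3-methylbut-2-enyl)-4H-chromen-4-one, via siloxypyrylium triflate 22 (not isolated), via bromo ketal cycloadduct 23 (not isolated), via bromodihydrochromenone 24 (not isolated), via 7-O-trimethylsilyl isoflavone 25 (not isolated)
Conditions: TMSOTf (1.2 equiv), 2,6-di-tert-butylpyridine (0.3 equiv), CH2Cl2, 0 → 23 °C; 16 (1.4 equiv), −78 → 0 °C; Et3N (5 equiv), 0 → 23 °C; citric acid, MeOH, 0 °C
Reagents that add atoms: none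
Why: Proposed new method: TMSOTf converts 21 into the 4-siloxypyrylium salt 22, the nucleophilic terminus C4 of diene 16 (future C8) adds to its C6 (future C8a) in a vinylogous Mukaiyama–Michael step, and the bromo silyl enol ether carbon so formed (future C4a) attacks the dimethoxycarbenium carbon (future C5) to give 23, a formal [4+2] union that could equally run as a concerted, highly asynchronous Diels–Alder reaction. Ring A, the only ring formed, thus closes as a six-membered carbocycle in the 6-(enolexo)-exo-trig mode (or suprafacially on both partners if concerted). A 1,4-elimination of methanol across C5 and C8 leads to 24, in which H-8a and Br-4a sit on adjacent sp3 carbons of a cyclohexadiene, so that Et3N should remove HBr with aromatization as driving force, and the bromine delivers the oxidation level without any oxidant that could touch the prenyl or isopropenyl groups. The closest known reaction types are the cycloaddition–aromatization of 1,1-dimethoxy-3-siloxydienes with halogenated quinones and the silyl triflate-mediated addition of 1,3-bis(silyloxy)dienes to chromones by way of benzopyrylium triflates, whereas a monocyclic bromopyranone has not served as the two-carbon partner. No stereocentre survives from the step, since C4a, C8 and C8a become sp2 and the remote silyloxy-bearing carbon is not involved. The step needs orientation and site selectivity: the push of the two methoxy groups and the siloxy group makes C4 of 16 the donor and the acetal carbon the acceptor, which fixes OMe at C5 and oxygen at C7, while C6 of 22 is preferred over C2 because bromine withdraws inductively, the twisted aryl group screens C2, and only the C6 adduct holds a leaving group that carries the sequence irreversibly to the arene.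

Step 13
Reactants: 26 8-[(2R)-2-(tert-butyldimethylsilyloxy)-3-methylbut-3-enyl]-3-[4-(tert-butyldimethylsilyloxy)phenyl]-7-hydroxy-5-methoxy-6-(3-methylbut-2-enyl)-4H-chromen-4-one
Product: 27 7-hydroxy-8-[(2R)-2-hydroxy-3-methylbut-3-enyl]-3-(4-hydroxyphenyl)-5-methoxy-6-(3-methylbut-2-enyl)-4H-chromen-4-one (CNP0324832.1)
Conditions: TBAF (3 equiv), AcOH (3 equiv), THF, 0 → 23 °C
Reagents that add atoms: none
Why: Fluoride cleavage of the aryl and the secondary alkyl silyl ether, buffered with acetic acid so that the base-sensitive C2 of ring C, the alkenes and the allylic carbinol centre remain untouched.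

**Compound list**
1 | methyl 4-chloro-4-oxobutanoate | COC(=O)CCC(=O)Cl | starting material
2 | methyl 4-[methoxy(methyl)amino]-4-oxobutanoate | COC(=O)CCC(=O)N(C)OC | intermediate
3 | isopropenylmagnesium bromide | C=C(C)[Mg]Br | starting material
4 | methyl 5-methyl-4-oxohex-5-enoate | C=C(C)C(=O)CCC(=O)OC | intermediate
5 | methyl (4R)-4-hydroxy-5-methylhex-5-enoate | C=C(C)[C@H](O)CCC(=O)OC | intermediate
6 | methyl (4R)-4-(tert-butyldimethylsilyloxy)-5-methylhex-5-enoate | C=C(C)[C@H](O[Si](C)(C)C(C)(C)C)CCC(=O)OC | intermediate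
7 | (4R)-4-(tert-butyldimethylsilyloxy)-5-methylhex-5-enoic acid | C=C(C)[C@H](O[Si](C)(C)C(C)(C)C)CCC(=O)O | intermediate
8 | 5-bromo-2-methylpent-2-ene | CC(C)=CCCBr | starting material
9 | tetramethyl orthocarbonate | COC(OC)(OC)OC | starting material
10 | 4-methylpent-3-enylmagnesium bromide (not isolated) | CC(C)=CCC[Mg]Br | intermediate
11 | 6,6,6-trimethoxy-2-methylhex-2-ene | CC(C)=CCCC(OC)(OC)OC | intermediate
12 | 1,1-dimethoxy-5-methylhexa-1,4-diene | COC(OC)=CCC=C(C)C | intermediate
13 | (4R)-4-(tert-butyldimethylsilyloxy)-5-methylhex-5-enoyl chloride (not isolated) | C=C(C)[C@H](O[Si](C)(C)C(C)(C)C)CCC(=O)Cl | intermediate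
14 | (6R)-6-(tert-butyldimethylsilyloxy)-1,1-dimethoxy-7-methyl-2-(3-methylbut-2-enyl)octa-1,7-dien-3-one | C=C(C)[C@H](O[Si](C)(C)C(C)(C)C)CCC(=O)C(CC=C(C)C)=C(OC)OC | intermediate
15 | lithium (Z)-enolate of 14 (not isolated) | C=C(C)[C@H](O[Si](C)(C)C(C)(C)C)C/C=C([O-])/C(CC=C(C)C)=C(OC)OC.[Li+] | intermediate
16 | (3Z,6R)-6-(tert-butyldimethylsilyloxy)-1,1-dimethoxy-7-methyl-2-(3-methylbut-2-enyl)-3-(trimethylsilyloxy)octa-1,3,7-triene | C=C(C)[C@H](O[Si](C)(C)C(C)(C)C)C/C=C(O[Si](C)(C)C)/C(CC=C(C)C)=C(OC)OC | intermediate
17 | 4H-pyran-4-one | O=c1ccocc1 | starting material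
18 | 3-bromo-4H-pyran-4-one (not isolated) | O=c1ccocc1Br | intermediate
19 | 3,5-dibromo-4H-pyran-4-one | O=c1c(Br)cocc1Br | intermediate
20 | 4-(tert-butyldimethylsilyloxy)phenylboronic acid | CC(C)(C)[Si](C)(C)Oc1ccc(B(O)O)cc1 | starting material
21 | 3-bromo-5-[4-(tert-butyldimethylsilyloxy)phenyl]-4H-pyran-4-one | O=c1c(Br)cocc1-c1ccc(O[Si](C)(C)C(C)(C)C)cc1 | intermediate
22 | 3-bromo-5-[4-(tert-butyldimethylsilyloxy)phenyl]-4-(trimethylsilyloxy)pyrylium triflate (not isolated) | C[Si](C)(C)Oc1c(Br)c[o+]cc1-c1ccc(O[Si](C)(C)C(C)(C)C)cc1.[O-]S(=O)(=O)C(F)(F)F | intermediate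
23 | 4a-bromo-5,5-dimethoxy-7-(trimethylsilyloxy)-4a,5,8,8a-tetrahydrochromen-4-one cycloadduct, configuration at C4a, C8 and C8a left open (not isolated) | C=C(C)[C@H](O[Si](C)(C)C(C)(C)C)CC1C(O[Si](C)(C)C)=C(CC=C(C)C)C(OC)(OC)C2(Br)C(=O)C(-c3ccc(O[Si](C)(C)C(C)(C)C)cc3)=COC12 | intermediate
24 | 4a-bromo-5-methoxy-7-(trimethylsilyloxy)-4a,8a-dihydrochromen-4-one, configuration at C4a and C8a left open (not isolated) | C=C(C)[C@H](O[Si](C)(C)C(C)(C)C)CC1=C(O[Si](C)(C)C)C(CC=C(C)C)=C(OC)C2(Br)C(=O)C(-c3ccc(O[Si](C)(C)C(C)(C)C)cc3)=COC12 | intermediate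
25 | 7-O-trimethylsilyl ether of 26 (not isolated) | C=C(C)[C@H](O[Si](C)(C)C(C)(C)C)Cc1c(O[Si](C)(C)C)c(CC=C(C)C)c(OC)c2c(=O)c(-c3ccc(O[Si](C)(C)C(C)(C)C)cc3)coc12 | intermediate
26 | 8-[(2R)-2-(tert-butyldimethylsilyloxy)-3-methylbut-3-enyl]-3-[4-(tert-butyldimethylsilyloxy)phenyl]-7-hydroxy-5-methoxy-6-(3-methylbut-2-enyl)-4H-chromen-4-one | C=C(C)[C@H](O[Si](C)(C)C(C)(C)C)Cc1c(O)c(CC=C(C)C)c(OC)c2c(=O)c(-c3ccc(O[Si](C)(C)C(C)(C)C)cc3)coc12 | intermediate
27 | 7-hydroxy-8-[(2R)-2-hydroxy-3-methylbut-3-enyl]-3-(4-hydroxyphenyl)-5-methoxy-6-(3-methylbut-2-enyl)-4H-chromen-4-one | C=C(C)[C@H](O)Cc1c(O)c(CC=C(C)C)c(OC)c2c(=O)c(-c3ccc(O)cc3)coc12 | target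

**Step count:** 13 steps in total.
**Longest linear sequence:** 9 steps (1, 2, 3, 4, 5, 8, 9, 12, 13).

**Steps most likely to fail**

Step 12. The diene may add at C2 instead of C6 of the pyrylium ion. The Michael adduct may stall before the second bond forms. Ring C may open by retro-oxa-Michael cleavage once the amine is added, before HBr is lost.

The fallback sets out from 21 and comes back at 26, and each operation belongs to an established reaction type.
- Palladium-catalysed C–S coupling with 4-methylbenzenethiol (Pd2(dba)3, Xantphos, iPr2NEt, dioxane, 90 °C) would give the sulfide 3-[4-(tert-butyldimethylsilyloxy)phenyl]-5-(4-methylphenylsulfanyl)-4H-pyran-4-one F1.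
- One equivalent of mCPBA (CH2Cl2, −40 °C) would give the sulfoxide 3-[4-(tert-butyldimethylsilyloxy)phenyl]-5-(4-methylphenylsulfinyl)-4H-pyran-4-one F2.
- α-Sulfinyl enones and sulfinylquinones are proven dienophiles for oxygenated dienes. Their adducts lose sulfenic acid by a thermal syn-elimination that uses exactly the cis H/S relationship set by the cycloaddition, so no base and no Lewis acid is needed.
- Warming F2 with 16 in toluene (23 → 80 °C) should give the sulfinyl ketal cycloadduct F3. This sheds 4-methylbenzenesulfenic acid and methanol to give 25, and the citric acid work-up of step 12 leads to 26.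

Step 8. The acylated dimethoxycarbenium ion may collapse by chloride-induced demethylation to the keto ester. Attack at the substituted ketene acetal carbon may be too slow. The supply of 12 depends on a harsh elimination in step 7.

The fallback sets out from 7 and comes back at 14. It installs the prenyl group after the acylation and avoids 12 altogether.
- Acid chloride 13, made as in step 8, would acylate commercial 1,1-dimethoxyethene (2,6-lutidine, CH2Cl2, 0 → 23 °C), which is the parent case of this reaction. The product is (6R)-6-(tert-butyldimethylsilyloxy)-1,1-dimethoxy-7-methylocta-1,7-dien-3-one F4.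
- Electrophilic iodination of the nucleophilic α-carbon of this push–pull alkene with NIS (CH2Cl2, 0 °C) would give (6R)-6-(tert-butyldimethylsilyloxy)-2-iodo-1,1-dimethoxy-7-methylocta-1,7-dien-3-one F5.
- A Stille coupling with tributyl(3-methylbut-2-enyl)stannane (Pd2(dba)3, AsPh3, DMF, 50 °C) would then deliver 14.

Step 11. Possible failures are double arylation, opening of the pyranone ring by the aqueous base, and loss of the aryl silyl ether.

The fallback sets out from 19 and comes back at 26 by inverting the order of annulation and arylation.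
- The symmetrical dibromide 19, which has two equivalent brominated enones and so no site problem, would be taken through the conditions of step 12 with 16. This would give 3-bromo-8-[(2R)-2-(tert-butyldimethylsilyloxy)-3-methylbut-3-enyl]-7-hydroxy-5-methoxy-6-(3-methylbut-2-enyl)-4H-chromen-4-one F6.
- A Suzuki–Miyaura coupling of this 3-bromochromone with 20 (Pd(OAc)2, SPhos, K3PO4, toluene/H2O, 50 °C), the standard isoflavone closure, would then give 26.

**Further compounds**
F1 | step 12 | 3-[4-(tert-butyldimethylsilyloxy)phenyl]-5-(4-methylphenylsulfanyl)-4H-pyran-4-one | Cc1ccc(Sc2cocc(-c3ccc(O[Si](C)(C)C(C)(C)C)cc3)c2=O)cc1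
F2 | step 12 | 3-[4-(tert-butyldimethylsilyloxy)phenyl]-5-(4-methylphenylsulfinyl)-4H-pyran-4-one | Cc1ccc(S(=O)c2cocc(-c3ccc(O[Si](C)(C)C(C)(C)C)cc3)c2=O)cc1
F3 | step 12 | 5,5-dimethoxy-4a-(4-methylphenylsulfinyl)-7-(trimethylsilyloxy)-4a,5,8,8a-tetrahydrochromen-4-one cycloadduct | C=C(C)[C@H](O[Si](C)(C)C(C)(C)C)CC1C(O[Si](C)(C)C)=C(CC=C(C)C)C(OC)(OC)C2(S(=O)c3ccc(C)cc3)C(=O)C(-c3ccc(O[Si](C)(C)C(C)(C)C)cc3)=COC12
F4 | step 8 | (6R)-6-(tert-butyldimethylsilyloxy)-1,1-dimethoxy-7-methylocta-1,7-dien-3-one | C=C(C)[C@H](O[Si](C)(C)C(C)(C)C)CCC(=O)C=C(OC)OC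
F5 | step 8 | (6R)-6-(tert-butyldimethylsilyloxy)-2-iodo-1,1-dimethoxy-7-methylocta-1,7-dien-3-one | C=C(C)[C@H](O[Si](C)(C)C(C)(C)C)CCC(=O)C(I)=C(OC)OC
F6 | step 11 | 3-bromo-8-[(2R)-2-(tert-butyldimethylsilyloxy)-3-methylbut-3-enyl]-7-hydroxy-5-methoxy-6-(3-methylbut-2-enyl)-4H-chromen-4-one | C=C(C)[C@H](O[Si](C)(C)C(C)(C)C)Cc1c(O)c(CC=C(C)C)c(OC)c2c(=O)c(Br)coc12
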